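## The problem

Target 10 is a trans-2-aryl-3-methyl-2,3-dihydro-1,4-benzodioxine: the dioxane ring is fused to a benzene ring (ring A) bearing a methoxy group at C5 and an (E)-propenal chain at C7, with a 3,4,5-trimethoxyphenyl group on C2 and a methyl group on C3. The two ring oxygens are not equivalent: O4 sits on C4a, next to the C5 methoxy group and para to the C7 chain, and is bonded to the methyl-bearing C3, whereas O1 is meta to the chain and bonded to the benzylic C2, so any synthesis must control which oxygen joins which carbon. C2 and C3 are the only stereocentres, adjacent and trans (2S,3S) with both substituents equatorial, so a reversible ring closure can set the relative configuration, with C3 controlling C2. The absolute configuration has no internal source and must come from a catalyst, a chiral building block or a resolution. C2 is a benzylic aryl ether on an electron-rich ring; it can ionise under acid, and under base through a quinone methide as long as the para oxygen is a free phenol, so it is the centre at risk of epimerisation. The enal is sensitive to oxidants, nucleophiles and base and should appear last. The enabling feature is that C2–C3 with its para-oxygenated aryl group is a propenylphenol unit and ring A is a catechol: the O4–C3/O1–C2 pattern is what results when the catechol oxygen para to the side chain couples with the β-carbon of a propenylphenol radical and the neighbouring hydroxyl traps the p-quinone methide, the 4-methoxy group of the trimethoxyphenyl ring being a masked phenol.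

## Retrosynthesis

**10 ⇒ 9 ⇒ 8 (side-chain oxidation level).** No skeletal bond is cut; the enal is traced to allylic alcohol 9 and then to methyl ester 8. The neighbouring cut, through the chain C=C back to a C7 aldehyde, would push a formyl-catechol into the oxidative coupling, where the aldehyde would have to survive Ag2O, a classical reagent for aldehyde-to-acid oxidation, and the olefination would then fall on the resolved, most valuable material. An acrylate ester survives oxidation, base and chromatography and keeps the para oxygen conjugated with the chain. The forward steps must give clean 1,2-reduction of the unsaturated ester and a mild allylic oxidation.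

**8 ⇒ 7 (resolution).** No bond is cut; the absolute problem is reduced to a relative one, because an enantioselective radical cross-coupling of this kind is beyond known chemistry. Racemic trans ester 7 is the chosen point for three reasons: C2 can no longer open once the phenol is capped, a neutral aromatic ester suits chiral stationary phases, and the last two steps then run only on the needed enantiomer. The forward step must give baseline separation on a preparative scale.

**7 ⇒ 6 (O–CH3).** The methyl–oxygen bond of the 4-methoxy group on the C2 aryl ring is cut, revealing the phenol 6 that the coupling requires. The forward step is an O-methylation mild enough not to open the dioxane.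

**6 ⇒ 2 + 4 via 5 (C3–O4 and C2–O1).** Both alkyl–oxygen bonds of the dioxane are cut, through p-quinone methide 5. Cutting the aryl–oxygen bonds instead would require a halogenated ring A and a preformed chiral diol. Cutting C2–C3 would leave the ring open and need aldol-type chemistry. The chosen cut removes the ring and both stereocentres at once and gives two flat, achiral C11 phenols, propenylphenol 2 and catechol 4. The forward reaction must favour cross- over homo-coupling, bond the catechol oxygen para to the acrylate to the β-carbon, and close to the trans ring.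

**2 ⇒ 1 and 4 ⇒ 3.** Propenylphenol 2 comes from commercial allylphenol 1 by moving the double bond into conjugation. Catechol 4 comes from commercial aldehyde 3 by cutting the acrylate C=C (stabilised Wittig reaction). Neither step needs a protecting group.

## Roads not taken

Alternative 1: The cut is through C3–O4 and C2–C3, leaving the ring open. Rh2(OAc)4 would decompose ethyl diazoacetate A2 in the presence of 2-bromo-4-(1,3-dioxolan-2-yl)-6-methoxyphenol A1. The phenol oxygen adds to the rhodium carbene, and the oxonium ylide is intercepted by 3,4,5-trimethoxybenzaldehyde A3, activated by a chiral phosphoric acid, to give ethyl (2R,3S)-2-[2-bromo-4-(1,3-dioxolan-2-yl)-6-methoxyphenoxy]-3-hydroxy-3-(3,4,5-trimethoxyphenyl)propanoate A4.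
- Merits: both stereocentres are set absolutely in one catalytic step, and regiochemistry is fixed by construction, because the phenol oxygen of A1 becomes O4 and its brominated carbon becomes C8a.
- Weak points: A3 is an electron-rich, poorly electrophilic aldehyde, so the ylide formed from A1 and A2 is likely to leak to the simple O–H insertion product by 1,2-proton shift. A4 still lacks the ring, and closing it needs a metal-catalysed aryl etherification of a secondary benzylic alcohol that can undergo retro-aldol cleavage under base. The ester carbon must then be reduced to a methyl group in three steps beside a β-aryloxy leaving group, followed by acetal removal and two-carbon extension. About ten steps result.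
- Comparison: this road is better on absolute configuration and at least equal on regiochemical certainty. The chosen plan offers instead a C3 that already carries its methyl group, ring and both C–O bonds formed in one step, and seven steps in all; it pays with a resolution.

Alternative 2: The cut is through the aryl–oxygen bonds O4–C4a and O1–C8a, with ring A carried as a cyclohexane-1,3-dione. Rh2(OAc)4 would convert methyl 4-diazo-3,5-dioxocyclohexane-1-carboxylate A6 into a carbene that inserts into the O–H bond of the methyl carbinol of (1S,2S)-1-[(tert-butyldimethylsilyl)oxy]-1-(3,4,5-trimethoxyphenyl)propan-2-ol A5. Acid then removes the silyl group and condenses the benzylic hydroxyl with one of the two equivalent carbonyls, giving methyl (2S,3S)-3-methyl-5-oxo-2-(3,4,5-trimethoxyphenyl)-2,3,5,6,7,8-hexahydro-1,4-benzodioxine-7-carboxylate A7.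
- Merits: both stereocentres of A5 come from an asymmetric dihydroxylation, so no resolution is needed, and the symmetry of A6 removes the regiochemical question.
- Weak points: ring A of A7 is at the wrong oxidation level. Dehydrogenation to the phenol, O-methylation and conversion of the ring ester into the propenal chain all remain. The acidic condensation and the aromatisation expose the ionisable C2 ether to epimerisation. Making A5 requires telling two secondary hydroxyls apart. About twelve steps result.
- Comparison: this road is better on stereocontrol and regiochemical certainty and clearly worse on length and redox economy. The chosen plan starts with ring A aromatic and fully substituted from a commercial aldehyde.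

Alternative 3: The cut is C3–O4, made by iodoetherification after C2–O1 has been formed as a branched allyl aryl ether. I2 with NaHCO3 would activate the vinyl group of methyl 4-hydroxy-3-methoxy-5-{[(1R)-1-(3,4,5-trimethoxyphenyl)prop-2-en-1-yl]oxy}benzoate A8. The phenol attacks the internal alkene carbon in a 6-exo closure to give methyl (2S,3R)-3-(iodomethyl)-5-methoxy-2-(3,4,5-trimethoxyphenyl)-2,3-dihydro-1,4-benzodioxine-7-carboxylate A9.
- Merits: A8 is open to catalytic enantioselective synthesis by branched-selective allylic etherification with [Ir(cod)Cl]2 and a chiral phosphoramidite, so C2 is catalyst-controlled, and the order of bond formation fixes the regiochemistry.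
- Weak points: C3 of A9 is set by 1,2-induction in an irreversible closure with no thermodynamic correction toward trans. The internal alkene carbon is deactivated by the adjacent C–O bond, so 7-endo attack competes. The α-aryl allyl aryl ether A8 can ionise or undergo Claisen rearrangement, and I2 can iodinate the trimethoxyphenyl ring. After the closure A9 still needs reductive deiodination and conversion of the benzoate into the propenal chain, and the catechol must be differentiated beforehand.
- Comparison: this road is better on absolute configuration at C2. On trans selectivity the chosen plan is stronger, because its closure passes through a quinone methide that can reopen, and it is several steps shorter and needs no protecting group.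

The chosen plan's own costs are that half of the material is lost at the resolution and that a radical cross-coupling is unlikely to be high-yielding. Both are accepted because the two partners are each one step from cheap commercial phenols.

Key step: step 3

Assumption: the route does not control absolute configuration; the enantiomers separated in step 5 are taken to be assigned by electronic circular dichroism against a computed spectrum, and the (2S,3S) enantiomer is carried on.

## Route

Step 1
Reactants: 1 4-allyl-2,6-dimethoxyphenol
Product: 2 (E)-2,6-dimethoxy-4-(prop-1-en-1-yl)phenol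
Conditions: KOH (3 equiv), ethylene glycol, 150 °C, N2; then aq. HCl
Reagents that add atoms: none
Why: Base-mediated prototropic isomerisation of an allylarene into conjugation (the eugenol-to-isoeugenol reaction); the E alkene is the thermodynamic product, and any Z isomer is tolerated because alkene geometry is erased in the quinone methide of step 3.

Step 2
Reactants: 3 3,4-dihydroxy-5-methoxybenzaldehyde
Product: 4 methyl (E)-3-(3,4-dihydroxy-5-methoxyphenyl)prop-2-enoate
Conditions: Ph3P=CHCO2Me (1.5 equiv), toluene–THF 4:1, 80 °C, N2
Reagents that add atoms: methyl (triphenylphosphoranylidene)acetate, COC(=O)C=P(c1ccccc1)(c1ccccc1)c1ccccc1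
Why: Wittig olefination with a stabilised ylide, which is E-selective; unprotected hydroxybenzaldehydes are established substrates for this ylide, because proton exchange between the phenols and the ylide is reversible and does not consume it, so no protection is needed.

Step 3
Reactants: 2 (E)-2,6-dimethoxy-4-(prop-1-en-1-yl)phenol; 4 methyl (E)-3-(3,4-dihydroxy-5-methoxyphenyl)prop-2-enoate
Product: 6 methyl (E)-3-[(2S*,3S*)-2-(4-hydroxy-3,5-dimethoxyphenyl)-5-methoxy-3-methyl-2,3-dihydro-1,4-benzodioxin-7-yl]prop-2-enoate (racemic trans), via p-quinone methide 5 (not isolated)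
Conditions: Ag2O (2 equiv), toluene–acetone 2:1, 20 °C, dark; 4 in excess (1.5 equiv), 2 added over 4 h
Reagents that add atoms: none
Why: Ag2O (monovalent silver, a one-electron oxidant) converts both phenols into phenoxyl radicals: that of 2 is delocalised onto the β-carbon of the propenyl chain, and the semiquinone of 4 carries its spin mainly on the oxygen para to the acrylate, which is flanked by a methoxy and a hydroxyl group and has the weakest O–H bond. Radical–radical coupling of this oxygen with the β-carbon forms C3–O4 and gives p-quinone methide 5; the neighbouring hydroxyl then adds to the quinone methide carbon in a 6-exo-trig conjugate addition that forms C2–O1, closes the dioxane ring and rearomatises the dimethoxyphenol ring. The closest known reaction type is the Ag2O- or Ag2CO3-mediated biomimetic cross-coupling of propenylphenols or cinnamyl alcohols with catechols, the established entry to 2-aryl-1,4-benzodioxane neolignans. C3 is created in the coupling without control and is racemic; C2 is set relative to C3 in the ring closure, whose chair-like transition state places methyl and aryl equatorial and leads to the trans ring. Because the free para-hydroxyl lets C2–O1 reopen through 5, cis material can drain to the more stable trans isomer. The step needs cross- over homo-coupling: the electron-rich β-carbon of the radical from 2 is polarity-matched with the electrophilic oxygen radical of the acrylate-bearing catechol, the acrylate's own β-carbon is electron-poor, and slow addition of 2 to an excess of 4 keeps the radical from 2 dilute. Regiochemistry rests on the difference between the two catechol oxygens, only one of which is doubly ortho-oxygenated and conjugated with the acrylate.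

Step 4
Reactants: 6 methyl (E)-3-[(2S*,3S*)-2-(4-hydroxy-3,5-dimethoxyphenyl)-5-methoxy-3-methyl-2,3-dihydro-1,4-benzodioxin-7-yl]prop-2-enoate (racemic trans)
Product: 7 methyl (E)-3-[(2S*,3S*)-5-methoxy-3-methyl-2-(3,4,5-trimethoxyphenyl)-2,3-dihydro-1,4-benzodioxin-7-yl]prop-2-enoate (racemic trans)
Conditions: MeI (3 equiv), K2CO3 (2 equiv), DMF, 20 °C
Reagents that add atoms: iodomethane, CI
Why: Williamson O-methylation (SN2 of the phenoxide on MeI); the hindered 2,6-dimethoxyphenoxide is still a good nucleophile in DMF, no stereocentre is touched, and capping the phenol closes the quinone methide pathway so that C2 is configurationally fixed from here on.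

Step 5
Reactants: 7 methyl (E)-3-[(2S*,3S*)-5-methoxy-3-methyl-2-(3,4,5-trimethoxyphenyl)-2,3-dihydro-1,4-benzodioxin-7-yl]prop-2-enoate (racemic trans)
Product: 8 methyl (E)-3-[(2S,3S)-5-methoxy-3-methyl-2-(3,4,5-trimethoxyphenyl)-2,3-dihydro-1,4-benzodioxin-7-yl]prop-2-enoate
Conditions: preparative HPLC, amylose tris(3,5-dimethylphenylcarbamate) on silica, hexane–i-PrOH, 25 °C
Reagents that add atoms: none
Why: Resolution of a racemate by preparative chromatography on a chiral stationary phase, a dependable operation for neutral aromatic esters; no bond is made or broken, so the trans relationship is untouched and the (2S,3S) enantiomer is simply selected.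

Step 6
Reactants: 8 methyl (E)-3-[(2S,3S)-5-methoxy-3-methyl-2-(3,4,5-trimethoxyphenyl)-2,3-dihydro-1,4-benzodioxin-7-yl]prop-2-enoate
Product: 9 (E)-3-[(2S,3S)-5-methoxy-3-methyl-2-(3,4,5-trimethoxyphenyl)-2,3-dihydro-1,4-benzodioxin-7-yl]prop-2-en-1-ol
Conditions: i-Bu2AlH (2.5 equiv), CH2Cl2, −78 °C; aq. potassium sodium tartrate
Reagents that add atoms: none
Why: 1,2-Reduction of an α,β-unsaturated ester to the allylic alcohol by i-Bu2AlH at low temperature, the standard cinnamate-to-cinnamyl alcohol reduction; the aryl ethers and the benzylic ether are inert and the E geometry is kept.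

Step 7
Reactants: 9 (E)-3-[(2S,3S)-5-methoxy-3-methyl-2-(3,4,5-trimethoxyphenyl)-2,3-dihydro-1,4-benzodioxin-7-yl]prop-2-en-1-ol
Product: 10 (E)-3-[(2S,3S)-5-methoxy-3-methyl-2-(3,4,5-trimethoxyphenyl)-2,3-dihydro-1,4-benzodioxin-7-yl]prop-2-enal
Conditions: activated MnO2 (15 equiv), CH2Cl2, 20 °C
Reagents that add atoms: none
Why: Chemoselective MnO2 oxidation of an allylic (cinnamyl) alcohol to the enal under neutral heterogeneous conditions; there is no over-oxidation and C2, C3 and the E alkene are unaffected.

## Compound list

1 | 4-allyl-2,6-dimethoxyphenol | COc1cc(CC=C)cc(OC)c1O | starting material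
2 | (E)-2,6-dimethoxy-4-(prop-1-en-1-yl)phenol | COc1cc(/C=C/C)cc(OC)c1O | intermediate
3 | 3,4-dihydroxy-5-methoxybenzaldehyde | COc1cc(C=O)cc(O)c1O | starting material
4 | methyl (E)-3-(3,4-dihydroxy-5-methoxyphenyl)prop-2-enoate | COc1cc(/C=C/C(=O)OC)cc(O)c1O | intermediate
5 | methyl (E)-3-[4-{[(2S*)-1-(3,5-dimethoxy-4-oxocyclohexa-2,5-dien-1-ylidene)propan-2-yl]oxy}-3-hydroxy-5-methoxyphenyl]prop-2-enoate (p-quinone methide, racemic, S enantiomer drawn) | C[C@H](Oc1c(O)cc(/C=C/C(=O)OC)cc1OC)C=C1C=C(OC)C(=O)C(OC)=C1 | intermediate (not isolated)
6 | methyl (E)-3-[(2S*,3S*)-2-(4-hydroxy-3,5-dimethoxyphenyl)-5-methoxy-3-methyl-2,3-dihydro-1,4-benzodioxin-7-yl]prop-2-enoate (racemic trans, 2S,3S enantiomer drawn) | COc1cc([C@@H]2Oc3cc(/C=C/C(=O)OC)cc(OC)c3O[C@H]2C)cc(OC)c1O | intermediate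
7 | methyl (E)-3-[(2S*,3S*)-5-methoxy-3-methyl-2-(3,4,5-trimethoxyphenyl)-2,3-dihydro-1,4-benzodioxin-7-yl]prop-2-enoate (racemic trans, 2S,3S enantiomer drawn) | COc1cc([C@@H]2Oc3cc(/C=C/C(=O)OC)cc(OC)c3O[C@H]2C)cc(OC)c1OC | intermediate
8 | methyl (E)-3-[(2S,3S)-5-methoxy-3-methyl-2-(3,4,5-trimethoxyphenyl)-2,3-dihydro-1,4-benzodioxin-7-yl]prop-2-enoate (single enantiomer) | COc1cc([C@@H]2Oc3cc(/C=C/C(=O)OC)cc(OC)c3O[C@H]2C)cc(OC)c1OC | intermediate
9 | (E)-3-[(2S,3S)-5-methoxy-3-methyl-2-(3,4,5-trimethoxyphenyl)-2,3-dihydro-1,4-benzodioxin-7-yl]prop-2-en-1-ol | COc1cc([C@@H]2Oc3cc(/C=C/CO)cc(OC)c3O[C@H]2C)cc(OC)c1OC | intermediate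
10 | (E)-3-[(2S,3S)-5-methoxy-3-methyl-2-(3,4,5-trimethoxyphenyl)-2,3-dihydro-1,4-benzodioxin-7-yl]prop-2-enal | COc1cc([C@@H]2Oc3cc(/C=C/C=O)cc(OC)c3O[C@H]2C)cc(OC)c1OC | target

## Step count and risks

Total: 7 steps (six reactions and one chromatographic resolution). Longest linear sequence: 6 steps (1 → 2 → 6 → 7 → 8 → 9 → 10; the branch from 3 is equally long).

**Step 3 (key step).** The likely failures are homo-coupling of either radical (dimerisation of 2 through its β-carbon, or of 4 through its own acrylate carbon), further oxidation of the product phenol, and coupling through the wrong catechol oxygen. The fallback makes the same two C–O bonds one after the other by polar chemistry; it sets out from catechol 4 and comes back to the route at 7, by-passing steps 3 and 4.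

The commercial ketone 1-(3,4,5-trimethoxyphenyl)propan-1-one F1 would be brominated with CuBr2 in EtOAc–CHCl3 at reflux to racemic 2-bromo-1-(3,4,5-trimethoxyphenyl)propan-1-one F2. Catechol 4, deprotonated only at its more acidic hydroxyl para to the acrylate by one equivalent of K2CO3 in DMF, would displace the bromide to give methyl (E)-3-[3-hydroxy-5-methoxy-4-{[1-oxo-1-(3,4,5-trimethoxyphenyl)propan-2-yl]oxy}phenyl]prop-2-enoate F3, which forms C3–O4. NaBH4 in MeOH at 0 °C would reduce the ketone to methyl (E)-3-[3-hydroxy-4-{[1-hydroxy-1-(3,4,5-trimethoxyphenyl)propan-2-yl]oxy}-5-methoxyphenyl]prop-2-enoate F4. BF3·OEt2 in CH2Cl2 at 0 °C would then ionise the benzylic alcohol; the neighbouring phenol traps the cation to form C2–O1, and reversible ionisation should favour the trans ring of racemic 7.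

In order, F1 is brominated to F2, then F2 alkylates 4 to give F3, then F3 is reduced to F4 and finally F4 closes to 7.

**Step 5.** The risk is insufficient discrimination of the enantiomers on the stationary phase, or low throughput, since the stereocentres are flanked only by ether oxygens and arenes. The fallback is a covalent resolution on the phenol; it sets out from 6 and comes back at 8.

Racemic 6 would be acylated with (1S)-camphanic chloride, that is (1S,4R)-4,7,7-trimethyl-3-oxo-2-oxabicyclo[2.2.1]heptane-1-carbonyl chloride, with Et3N and DMAP in CH2Cl2. Two diastereomeric esters result: 2,6-dimethoxy-4-[(2S,3S)-5-methoxy-7-[(E)-3-methoxy-3-oxoprop-1-en-1-yl]-3-methyl-2,3-dihydro-1,4-benzodioxin-2-yl]phenyl (1S,4R)-4,7,7-trimethyl-3-oxo-2-oxabicyclo[2.2.1]heptane-1-carboxylate F5 and 2,6-dimethoxy-4-[(2R,3R)-5-methoxy-7-[(E)-3-methoxy-3-oxoprop-1-en-1-yl]-3-methyl-2,3-dihydro-1,4-benzodioxin-2-yl]phenyl (1S,4R)-4,7,7-trimethyl-3-oxo-2-oxabicyclo[2.2.1]heptane-1-carboxylate F6. They would be separated by crystallisation or silica chromatography. The chiral unit is remote from C2 and C3, so this separation is itself not assured. K2CO3 in MeOH would then cleave the aryl ester and release methyl (E)-3-[(2S,3S)-2-(4-hydroxy-3,5-dimethoxyphenyl)-5-methoxy-3-methyl-2,3-dihydro-1,4-benzodioxin-7-yl]prop-2-enoate F7. C3 is untouched throughout, so the enantiomeric purity is anchored there. Methylation under the conditions of step 4 would give 8.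

In order, 6 is acylated to F5 plus F6 and the two are separated, then F6 is set aside, F5 is cleaved to F7 and F7 is methylated to 8.

**Step 2.** The risk is sluggish olefination of an electron-rich, hydrogen-bonded aldehyde, with air oxidation of the catechol during prolonged heating. The fallback sets out from 3 and comes back at 4. Aldehyde 3 would undergo Knoevenagel–Doebner condensation with malonic acid (pyridine, catalytic piperidine, 90 °C) to give (E)-3-(3,4-dihydroxy-5-methoxyphenyl)prop-2-enoic acid F8. Fischer esterification (MeOH, catalytic H2SO4, reflux) would then give 4.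

In order, 3 is condensed to F8 and then F8 is esterified to 4.

**Step 4.** The risk is base-induced opening of the dioxane through the quinone methide before the hindered phenoxide is alkylated, which would erode the trans configuration at C2. As a fallback, 6 would be methylated by a Mitsunobu etherification (MeOH, PPh3, diisopropyl azodicarboxylate, THF, 0 °C), which works without carbonate base. It sets out from 6 and comes back at 7.

No new compound arises on this path, which the entry F0 records.

## Further compounds

F1 | step 3 | 1-(3,4,5-trimethoxyphenyl)propan-1-one | CCC(=O)c1cc(OC)c(OC)c(OC)c1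
F2 | step 3 | 2-bromo-1-(3,4,5-trimethoxyphenyl)propan-1-one (racemic) | CC(Br)C(=O)c1cc(OC)c(OC)c(OC)c1
F3 | step 3 | methyl (E)-3-[3-hydroxy-5-methoxy-4-{[1-oxo-1-(3,4,5-trimethoxyphenyl)propan-2-yl]oxy}phenyl]prop-2-enoate (racemic) | COC(=O)/C=C/c1cc(O)c(OC(C)C(=O)c2cc(OC)c(OC)c(OC)c2)c(OC)c1
F4 | step 3 | methyl (E)-3-[3-hydroxy-4-{[1-hydroxy-1-(3,4,5-trimethoxyphenyl)propan-2-yl]oxy}-5-methoxyphenyl]prop-2-enoate (racemic, both diastereomers) | COC(=O)/C=C/c1cc(O)c(OC(C)C(O)c2cc(OC)c(OC)c(OC)c2)c(OC)c1
F5 | step 5 | 2,6-dimethoxy-4-[(2S,3S)-5-methoxy-7-[(E)-3-methoxy-3-oxoprop-1-en-1-yl]-3-methyl-2,3-dihydro-1,4-benzodioxin-2-yl]phenyl (1S,4R)-4,7,7-trimethyl-3-oxo-2-oxabicyclo[2.2.1]heptane-1-carboxylate | COc1cc([C@@H]2Oc3cc(/C=C/C(=O)OC)cc(OC)c3O[C@H]2C)cc(OC)c1OC(=O)[C@]12OC(=O)[C@](C)(CC1)C2(C)C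
F6 | step 5 | 2,6-dimethoxy-4-[(2R,3R)-5-methoxy-7-[(E)-3-methoxy-3-oxoprop-1-en-1-yl]-3-methyl-2,3-dihydro-1,4-benzodioxin-2-yl]phenyl (1S,4R)-4,7,7-trimethyl-3-oxo-2-oxabicyclo[2.2.1]heptane-1-carboxylate | COc1cc([C@H]2Oc3cc(/C=C/C(=O)OC)cc(OC)c3O[C@@H]2C)cc(OC)c1OC(=O)[C@]12OC(=O)[C@](C)(CC1)C2(C)C
F7 | step 5 | methyl (E)-3-[(2S,3S)-2-(4-hydroxy-3,5-dimethoxyphenyl)-5-methoxy-3-methyl-2,3-dihydro-1,4-benzodioxin-7-yl]prop-2-enoate (single enantiomer) | COc1cc([C@@H]2Oc3cc(/C=C/C(=O)OC)cc(OC)c3O[C@H]2C)cc(OC)c1O
F8 | step 2 | (E)-3-(3,4-dihydroxy-5-methoxyphenyl)prop-2-enoic acid | COc1cc(/C=C/C(=O)O)cc(O)c1O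
F0 | step 4 | none | none
A1 | alternative 1 | 2-bromo-4-(1,3-dioxolan-2-yl)-6-methoxyphenol | COc1cc(C2OCCO2)cc(Br)c1O
A2 | alternative 1 | ethyl diazoacetate | CCOC(=O)C=[N+]=[N-]
A3 | alternative 1 | 3,4,5-trimethoxybenzaldehyde | COc1cc(C=O)cc(OC)c1OC
A4 | alternative 1 | ethyl (2R,3S)-2-[2-bromo-4-(1,3-dioxolan-2-yl)-6-methoxyphenoxy]-3-hydroxy-3-(3,4,5-trimethoxyphenyl)propanoate | COc1cc([C@H](O)[C@H](C(=O)OCC)Oc2c(Br)cc(C3OCCO3)cc2OC)cc(OC)c1OC
A5 | alternative 2 | (1S,2S)-1-[(tert-butyldimethylsilyl)oxy]-1-(3,4,5-trimethoxyphenyl)propan-2-ol | COc1cc([C@H](O[Si](C)(C)C(C)(C)C)[C@H](C)O)cc(OC)c1OC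
A6 | alternative 2 | methyl 4-diazo-3,5-dioxocyclohexane-1-carboxylate | COC(=O)C1CC(=O)C(=[N+]=[N-])C(=O)C1
A7 | alternative 2 | methyl (2S,3S)-3-methyl-5-oxo-2-(3,4,5-trimethoxyphenyl)-2,3,5,6,7,8-hexahydro-1,4-benzodioxine-7-carboxylate (epimer mixture at C7) | COc1cc([C@@H]2OC3=C(O[C@H]2C)C(=O)CC(C(=O)OC)C3)cc(OC)c1OC
A8 | alternative 3 | methyl 4-hydroxy-3-methoxy-5-{[(1R)-1-(3,4,5-trimethoxyphenyl)prop-2-en-1-yl]oxy}benzoate | COc1cc([C@@H](C=C)Oc2cc(C(=O)OC)cc(OC)c2O)cc(OC)c1OC
A9 | alternative 3 | methyl (2S,3R)-3-(iodomethyl)-5-methoxy-2-(3,4,5-trimethoxyphenyl)-2,3-dihydro-1,4-benzodioxine-7-carboxylate (trans) | COc1cc([C@@H]2Oc3cc(C(=O)OC)cc(OC)c3O[C@H]2CI)cc(OC)c1OC
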